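## Analysis of the target

Epiphorellic acid 1 (19) consists of two pentyl-substituted benzoate rings joined by a diaryl ether oxygen. It has no stereocentre, and rotation about the ether bonds is free, so there is no stereochemical problem. Ring A is a methyl benzoate: counted from the ester-bearing carbon C1, it carries the ether oxygen at C2, a free hydroxyl at C4 and the pentyl chain at C6, with hydrogen at C3 and C5. Ring B is a free salicylic-type acid with the carboxyl at C1′, a chelated hydroxyl at C2′, a methoxy group at C4′, the ether oxygen at C5′ and a pentyl chain at C6′. The sensitive points are the 2-hydroxy-6-alkylbenzoic acid of ring B, which decarboxylates on heating or in strong acid, and the need to keep a methyl ester on one ring apart from a free acid on the other. Two free phenols beside one methyl ether also rule out any late dealkylation. The hard bond is the ether itself: it links ring A C2, ortho to the ester, to ring B C5′, which is flanked by methoxy and pentyl, and both rings are electron-rich, so Ullmann or SNAr coupling is poorly suited. The strategy rests on the pattern around ring A C1: the ester carbon lies between the aryloxy carbon C2 and the pentyl carbon C6, with the hydroxyl para at C4. This is the C4(OAr)–C5(CO2Me)–C6(pentyl) array of a 2-pyranone, whose C3 becomes ring A C3 and whose O1–C2 lactone bridge is replaced by the two carbons C4 and C5.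

## Retrosynthetic reasoning

**19 from 18.** The last step should only free the ring B carboxyl. A benzyl ester on ring B, removed by hydrogenolysis at room temperature, leaves the ring A methyl ester, the methyl ether and the diaryl ether untouched and spares the acid from heat. The two carboxyl groups are therefore told apart from the outset: methyl on the ring A carbon skeleton, benzyl on ring B.

**18 from 11 and 13.** Ring A is cut at C3–C4 and C5–C6, the two bonds farthest from the ether. Cutting the ether C–O bond on ring A instead would demand an arylation at a hindered, electron-rich arene carbon. The cut chosen here returns pyranone 11, which already carries the aryloxy, ester and pentyl groups in sequence, and the two-carbon partner 13, which brings the C4 oxygen at the correct oxidation level. The forward reaction has to join the CH2 of 13 to pyranone C6 and its acetal carbon to C3, giving bridged lactone 15. Decarboxylation then gives diene 16, and loss of one silyloxy group gives arene 17, from which 18 is freed on work-up. The chelated ring B hydroxyl is expected to be silylated in the flask (14), which serves as a transient protection.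

**13 from 12.** The ketene acetal is the O-silylated enolate of silyl ester 12; only one C–H deprotonation and one O–Si bond formation are needed.

**11 from 5 and 10.** The C4–O bond of the pyranone is cut. In the forward direction the phenoxide of 10 adds to C4 of sulfonate 5 and the sulfonate leaves. C4 is β to both the lactone and the ester carbonyl, so the hindered phenoxide meets a strongly electrophilic sp2 carbon and not an unactivated arene. The reaction must use the C5′ oxygen of 10 and not the C2′ oxygen; the latter is hydrogen-bonded to the benzyl ester and is a much weaker nucleophile.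

**5 from 4, 3, 1 and 2.** Sulfonylation of the acidic 4-hydroxyl of 4 gives 5. Pyranone 4 is opened at its lactone C–O bond to tricarbonyl 3, the only six-membered lactone this compound can form. Compound 3 is cut at the bond between C2 of keto diester 1 and the acyl carbon of 2. This one C-acylation places the future ring A ester and pentyl group on adjacent carbons.

**10 from 8, 7 and 6.** The C5′–O bond is cut by way of aryl sulfate 9: a para-hydroxylation of the Elbs type on phenol 8, whose only free position para to the phenoxide oxygen is C5′. Phenol 8 comes from 7 by methylation of the non-chelated hydroxyl, and 7 from acid 6 by benzylation of the carboxylate.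

## Alternatives that were turned down

**Alternative 1:** The ether bond from the ring A C2 oxygen to ring B C5′ is made inside a para-depside, and the resulting seven-membered lactone is opened afterwards.
- Key step: constant-current anodic oxidation of para-depside A1 to depsidone A2, closing the dioxepinone ring by O–C coupling; methanolysis of the lactone then gives the ring A methyl ester.
- For: it follows the likely biosynthesis, draws both halves from the same olivetolate stock, and forms the hindered ether intramolecularly. The lactone opening places the methyl ester on ring A without ambiguity.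
- Against: the oxidation has to act on the chelated ring A hydroxyl while the more easily oxidised resorcinol ring B is spared. Coupling at ring B C3′, C–C coupling and over-oxidation to quinones are all open. Methanolysis also leaves the ring B C4′ hydroxyl free, so a selective methylation and two deprotections (tert-butyl ester, benzyl ether) follow: four steps after the key step against one.
- Comparison: it is stronger in fragment economy and in making the ether bond intramolecularly. The chosen route offers instead a bond-forming site fixed by functional groups (one sulfonate, one nucleophilic phenol), a cycloaddition whose orientation follows from polarisation, and a ring B that arrives with its methoxy group in place.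

**Alternative 2:** Ring B is cut at C1′–C6′ and C2′–C3′ and built as a cyclohexane-1,3-dione on an enone that already carries ring A.
- Key step: malonate A4 adds to enone A3 in a Michael reaction and the adduct closes by Dieckmann condensation to dione A5; dehydrogenation to the resorcylate, methylation of the C4′ hydroxyl and debenzylation follow.
- For: the ether oxygen is attached by simple alkylation chemistry before ring B exists, so no hindered arylation is needed. The Michael–Dieckmann sequence is the standard entry to 6-alkylresorcylates and fixes the ring B substitution by construction.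
- Against: A3 has a donor oxygen on its α-carbon and an alkyl group on its β-carbon, which makes it a poor and hindered Michael acceptor, and its preparation by aldol condensation is regiochemically ambiguous. The decisive weakness is in A5, which sits at the dihydroresorcinol oxidation level with the aryloxy group on an sp3 ring carbon. Elimination of the ring A phenol aromatises the ring as well as dehydrogenation does, and it would destroy the ether. Three stereocentres are made only to be erased.
- Comparison: it is equal or stronger in the ease of first making the ether bond. The chosen route offers an aromatisation in which the only leaving groups are the lactone bridge and a silyloxy group, while the ether oxygen stays on an sp2 carbon throughout, and it needs no oxidation step.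

**Alternative 3:** The ether C–O bond at ring A C2 and the bond from ring A C1 to its carboxyl carbon are both made on an aryne.
- Key step: fluoride-triggered generation of aryne A6, addition of the caesium phenoxide of A7 at the aryne carbon remote from the triflyloxy group, and carboxylation of the resulting ortho aryl anion to give acid A8.
- For: three components and two bonds in one operation. The hindered ether forms by addition to a very reactive intermediate, and the inductive triflyloxy group directs the orientation.
- Against: the aryl anion can be protonated or can attack the neighbouring triflate before it is carboxylated, and the phenoxide itself is reversibly carboxylated. The aryne precursor needs several steps and ring B needs an extra benzyl ether. After the key step come methyl esterification, an sp2–sp3 coupling to put the pentyl chain on a triflate beside the ester, and global debenzylation.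
- Comparison: it is stronger in convergence and in bonds formed per step. The chosen route offers the pentyl chain and the methyl ester in place from the first step, no transition-metal coupling, and a single step after the key step.

Key step: step 9

Remark on the chemistry: the excess of ketene acetal 13 in step 9 is assumed to silylate the chelated ring B hydroxyl of 11 before the cycloaddition; this is written into the equation of that step.

## Route

Step 1
Reactants: 1 dimethyl 3-oxopentanedioate; 2 hexanoyl chloride
Product: 3 dimethyl 2-hexanoyl-3-oxopentanedioate
Conditions: MgCl2 (1.0 equiv), pyridine (2.0 equiv), CH2Cl2, 0 °C → rt; 1 M HCl work-up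
Reagents that add atoms: none
Why: Soft enolisation of 1 as its magnesium chelate (Rathke-type C-acylation of a β-keto ester) should direct the acid chloride to carbon, and the tricarbonyl product stays bound as an unreactive chelate until the acidic work-up; one equivalent of 2 limits acylation of the second methylene group.

Step 2
Reactants: 3 dimethyl 2-hexanoyl-3-oxopentanedioate
Product: 4 methyl 4-hydroxy-2-oxo-6-pentyl-2H-pyran-5-carboxylate
Conditions: conc. H2SO4, 0 °C → rt; ice
Reagents that add atoms: none
Why: Acid-promoted lactonisation: the enol oxygen of the hexanoyl ketone attacks the remote ester carbonyl through a six-membered transition state (6-exo-trig) with loss of methanol, and this 4-hydroxy-2-pyranone is the only six-membered lactone that 3 can form; without heating, the 5-ester should be neither hydrolysed nor lost.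

Step 3
Reactants: 4 methyl 4-hydroxy-2-oxo-6-pentyl-2H-pyran-5-carboxylate
Product: 5 methyl 4-[(4-methylphenyl)sulfonyloxy]-2-oxo-6-pentyl-2H-pyran-5-carboxylate
Conditions: TsCl, Et3N, cat. DMAP, CH2Cl2, 0 °C
Reagents that add atoms: p-toluenesulfonyl chloride, Cc1ccc(cc1)S(=O)(=O)Cl
Why: O-Sulfonylation of the acidic vinylogous carboxylic acid of a 4-hydroxy-2-pyranone is standard and occurs at the C4 oxygen, which places a leaving group on the carbon that is β to both the lactone and the ester carbonyl.

Step 4
Reactants: 6 olivetolic acid (2,4-dihydroxy-6-pentylbenzoic acid)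
Product: 7 benzyl 2,4-dihydroxy-6-pentylbenzoate
Conditions: BnBr, KHCO3, DMF, rt
Reagents that add atoms: benzyl bromide, BrCc1ccccc1
Why: Carboxylate O-alkylation with a weak base: KHCO3 deprotonates only the carboxylic acid, so the phenols are left alone, and room temperature avoids decarboxylation of the β-resorcylic acid.

Step 5
Reactants: 7 benzyl 2,4-dihydroxy-6-pentylbenzoate
Product: 8 benzyl 2-hydroxy-4-methoxy-6-pentylbenzoate
Conditions: MeI (1.1 equiv), K2CO3 (1.1 equiv), acetone, rt → 40 °C
Reagents that add atoms: iodomethane, CI
Why: Chemoselective Williamson etherification: the C2′ hydroxyl is held in a hydrogen bond to the ester carbonyl and is a poor nucleophile, so one equivalent of MeI should methylate the C4′ hydroxyl only.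

Step 6
Reactants: 8 benzyl 2-hydroxy-4-methoxy-6-pentylbenzoate
Product: 10 benzyl 2,5-dihydroxy-4-methoxy-6-pentylbenzoate, via potassium aryl sulfate 9 (not isolated)
Conditions: K2S2O8, 10% aq NaOH, pyridine, 5 °C → rt; then aq HCl, 70 °C
Reagents that add atoms: potassium peroxodisulfate, [K+].[K+].[O-]S(=O)(=O)OOS(=O)(=O)[O-]
Why: Elbs persulfate oxidation: the phenoxide of 8 attacks a peroxide oxygen through its para carbon C5′, the only free position para to the phenoxide oxygen, giving sulfate 9, which is protected from further oxidation and is hydrolysed by acid to the hydroquinone; salicylic acid derivatives are classical substrates, and the doubly ortho-substituted benzyl ester should resist the cold dilute alkali.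

Step 7
Reactants: 10 benzyl 2,5-dihydroxy-4-methoxy-6-pentylbenzoate; 5 methyl 4-[(4-methylphenyl)sulfonyloxy]-2-oxo-6-pentyl-2H-pyran-5-carboxylate
Product: 11 methyl 4-[3-(benzyloxycarbonyl)-4-hydroxy-6-methoxy-2-pentylphenoxy]-2-oxo-6-pentyl-2H-pyran-5-carboxylate
Conditions: K2CO3 (1.1 equiv), MeCN, 0 °C → rt
Reagents that add atoms: none
Why: Addition–elimination (vinylogous acyl substitution) at pyranone C4, which is β to two carbonyl groups; with one equivalent of mild base the non-chelated C5′ phenoxide of 10 is the reacting nucleophile, the hydrogen-bonded C2′ hydroxyl being far less nucleophilic, and the sulfonate leaves irreversibly.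

Step 8
Reactants: 12 trimethylsilyl acetate
Product: 13 1,1-bis(trimethylsilyloxy)ethene
Conditions: LiN(iPr)2, THF, −78 °C; TMSCl, −78 °C → rt; filtration, distillation
Reagents that add atoms: chlorotrimethylsilane, C[Si](C)(C)Cl
Why: Deprotonation of the silyl ester at −78 °C and O-silylation of the lithium enolate is the standard preparation of ketene bis(silyl) acetals; the product is isolated with exclusion of moisture.

Step 9
Reactants: 11 methyl 4-[3-(benzyloxycarbonyl)-4-hydroxy-6-methoxy-2-pentylphenoxy]-2-oxo-6-pentyl-2H-pyran-5-carboxylate; 13 1,1-bis(trimethylsilyloxy)ethene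
Product: 18 methyl 2-[3-(benzyloxycarbonyl)-4-hydroxy-6-methoxy-2-pentylphenoxy]-4-hydroxy-6-pentylbenzoate, via O-silylated pyranone 14 (not isolated), via bridged bicyclic lactone 15 (not isolated), via bis(silyloxy)cyclohexadiene 16 (not isolated), via bis(trimethylsilyl) ether 17 (not isolated)
Conditions: 13 (4 equiv), PhMe, 110 °C, sealed tube, Ar; concentrate; 1 M HCl, THF, rt
Reagents that add atoms: none
Why: The excess of 13 should first silylate the chelated ring B hydroxyl to give 14, which protects it in the flask. In an inverse-demand Diels–Alder reaction the nucleophilic CH2 terminus of 13 then bonds to pyranone C6 (δ to the lactone carbonyl and β to the 5-ester, the most electrophilic diene carbon) and the acetal carbon bonds to C3, giving the 2-oxabicyclo[2.2.2]octenone 15, probably by an asynchronous path in which the C6–CH2 bond leads. Ring A is thereby closed by an intermolecular [4+2] cycloaddition that forms both new bonds (ring A C5–C6 and C3–C4); 15 loses CO2 by retro-[4+2] to diene 16, 1,2-elimination of trimethylsilanol from 16 gives arene 17, and the acidic work-up hydrolyses both silyl ethers. The closest known reaction type is the thermal cycloaddition of 5-alkoxycarbonyl-2-pyranones with ketene acetals, which gives para-oxygenated benzoates after loss of CO2 and one oxygen substituent. No stereocentre remains: the two bridgehead centres of 15 are formed as a racemate and vanish on decarboxylation. The step needs regioselectivity, which the matched polarisation of ester-activated C6 and the acetal CH2 should secure and which places the new oxygen para to the ester, and it needs retention of the aryloxy group, which the absence of base or Lewis acid favours and which is certain once 16 is reached, because there the aryloxy group sits on an sp2 carbon and cannot be eliminated.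

Step 10
Reactants: 18 methyl 2-[3-(benzyloxycarbonyl)-4-hydroxy-6-methoxy-2-pentylphenoxy]-4-hydroxy-6-pentylbenzoate
Product: 19 epiphorellic acid 1 (6-hydroxy-3-[5-hydroxy-2-(methoxycarbonyl)-3-pentylphenoxy]-4-methoxy-2-pentylbenzoic acid)
Conditions: H2 (1 atm), 10% Pd/C, EtOAc, rt
Reagents that add atoms: none
Why: Hydrogenolysis of a benzyl ester over Pd/C under neutral conditions at room temperature; the methyl ester, methyl ether, diaryl ether and phenols are inert, and the salicylic-type acid is not exposed to heat or acid, which avoids decarboxylation.

## Compound list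

1 | dimethyl 3-oxopentanedioate | COC(=O)CC(=O)CC(=O)OC | starting material
2 | hexanoyl chloride | CCCCCC(=O)Cl | starting material
3 | dimethyl 2-hexanoyl-3-oxopentanedioate (keto form drawn; the methine is enolised and configurationally labile) | CCCCCC(=O)C(C(=O)OC)C(=O)CC(=O)OC | intermediate
4 | methyl 4-hydroxy-2-oxo-6-pentyl-2H-pyran-5-carboxylate | CCCCCc1oc(=O)cc(O)c1C(=O)OC | intermediate
5 | methyl 4-[(4-methylphenyl)sulfonyloxy]-2-oxo-6-pentyl-2H-pyran-5-carboxylate | CCCCCc1oc(=O)cc(OS(=O)(=O)c2ccc(C)cc2)c1C(=O)OC | intermediate
6 | olivetolic acid (2,4-dihydroxy-6-pentylbenzoic acid) | CCCCCc1cc(O)cc(O)c1C(=O)O | starting material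
7 | benzyl 2,4-dihydroxy-6-pentylbenzoate | CCCCCc1cc(O)cc(O)c1C(=O)OCc1ccccc1 | intermediate
8 | benzyl 2-hydroxy-4-methoxy-6-pentylbenzoate | CCCCCc1cc(OC)cc(O)c1C(=O)OCc1ccccc1 | intermediate
9 | potassium 3-(benzyloxycarbonyl)-4-hydroxy-6-methoxy-2-pentylphenyl sulfate | CCCCCc1c(OS(=O)(=O)[O-])c(OC)cc(O)c1C(=O)OCc1ccccc1.[K+] | intermediate
10 | benzyl 2,5-dihydroxy-4-methoxy-6-pentylbenzoate | CCCCCc1c(O)c(OC)cc(O)c1C(=O)OCc1ccccc1 | intermediate
11 | methyl 4-[3-(benzyloxycarbonyl)-4-hydroxy-6-methoxy-2-pentylphenoxy]-2-oxo-6-pentyl-2H-pyran-5-carboxylate | CCCCCc1oc(=O)cc(Oc2c(OC)cc(O)c(C(=O)OCc3ccccc3)c2CCCCC)c1C(=O)OC | intermediate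
12 | trimethylsilyl acetate | CC(=O)O[Si](C)(C)C | starting material
13 | 1,1-bis(trimethylsilyloxy)ethene (ketene bis(trimethylsilyl) acetal) | C=C(O[Si](C)(C)C)O[Si](C)(C)C | intermediate
14 | methyl 4-[3-(benzyloxycarbonyl)-6-methoxy-2-pentyl-4-(trimethylsilyloxy)phenoxy]-2-oxo-6-pentyl-2H-pyran-5-carboxylate | CCCCCc1oc(=O)cc(Oc2c(OC)cc(O[Si](C)(C)C)c(C(=O)OCc3ccccc3)c2CCCCC)c1C(=O)OC | intermediate
15 | methyl 5-[3-(benzyloxycarbonyl)-6-methoxy-2-pentyl-4-(trimethylsilyloxy)phenoxy]-3-oxo-1-pentyl-8,8-bis(trimethylsilyloxy)-2-oxabicyclo[2.2.2]oct-5-ene-6-carboxylate (racemic; one enantiomer drawn, the relative configuration of the bridgeheads is fixed by the bridge) | CCCCC[C@@]12OC(=O)[C@@H](C(Oc3c(OC)cc(O[Si](C)(C)C)c(C(=O)OCc4ccccc4)c3CCCCC)=C1C(=O)OC)C(O[Si](C)(C)C)(O[Si](C)(C)C)C2 | intermediate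
16 | methyl 6-[3-(benzyloxycarbonyl)-6-methoxy-2-pentyl-4-(trimethylsilyloxy)phenoxy]-2-pentyl-4,4-bis(trimethylsilyloxy)cyclohexa-1,5-diene-1-carboxylate | CCCCCC1=C(C(=O)OC)C(Oc2c(OC)cc(O[Si](C)(C)C)c(C(=O)OCc3ccccc3)c2CCCCC)=CC(O[Si](C)(C)C)(O[Si](C)(C)C)C1 | intermediate
17 | methyl 2-[3-(benzyloxycarbonyl)-6-methoxy-2-pentyl-4-(trimethylsilyloxy)phenoxy]-6-pentyl-4-(trimethylsilyloxy)benzoate | CCCCCc1cc(O[Si](C)(C)C)cc(Oc2c(OC)cc(O[Si](C)(C)C)c(C(=O)OCc3ccccc3)c2CCCCC)c1C(=O)OC | intermediate
18 | methyl 2-[3-(benzyloxycarbonyl)-4-hydroxy-6-methoxy-2-pentylphenoxy]-4-hydroxy-6-pentylbenzoate | CCCCCc1cc(O)cc(Oc2c(OC)cc(O)c(C(=O)OCc3ccccc3)c2CCCCC)c1C(=O)OC | intermediate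
19 | epiphorellic acid 1 (6-hydroxy-3-[5-hydroxy-2-(methoxycarbonyl)-3-pentylphenoxy]-4-methoxy-2-pentylbenzoic acid) | CCCCCc1cc(O)cc(Oc2c(OC)cc(O)c(C(=O)O)c2CCCCC)c1C(=O)OC | target

## Step count and risk

Total step count: 10. Longest linear sequence: 6 steps (steps 1, 2, 3, 7, 9, 10; the ring B branch through steps 4, 5, 6, 7, 9, 10 is equally long).

**Step 9 (key step).** The cycloaddition may be too slow on a diene that carries a donor aryloxy group at C4 and a fully substituted C6. In that case thermal silyl migration or hydrolytic loss of the ketene acetal, or conjugate displacement of the aryloxide at C4, would overtake ring formation. The fallback gives up the pyranone route to ring A and forms the ether by a palladium-catalysed coupling. It sets out from 6 and 10 and rejoins the route at 19.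
- Acid 6 would be esterified with MeI/KHCO3 to methyl 2,4-dihydroxy-6-pentylbenzoate F1.
- F1 would be benzylated at the non-chelated hydroxyl (BnBr, K2CO3) to methyl 4-(benzyloxy)-2-hydroxy-6-pentylbenzoate F2.
- F2 would be converted with Tf2O/pyridine into methyl 4-(benzyloxy)-6-pentyl-2-(trifluoromethylsulfonyloxy)benzoate F3.
- F3 would be coupled with 10 by Buchwald–Hartwig etherification (Pd(OAc)2, 2-di-tert-butylphosphino-2′,4′,6′-triisopropylbiphenyl, K3PO4, PhMe, 100 °C) to methyl 4-(benzyloxy)-2-[3-(benzyloxycarbonyl)-4-hydroxy-6-methoxy-2-pentylphenoxy]-6-pentylbenzoate F4.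
- Hydrogenolysis of F4 under the conditions of step 10 removes both benzyl groups and gives 19.

**Step 6.** Conversion in the persulfate oxidation may stay low because the lipophilic phenoxide dissolves poorly in aqueous alkali. The benzyl ester may be partly saponified, and the hydroquinone may be air-oxidised during the hot acid hydrolysis. The fallback replaces the two-electron hydroxylation by oxidation to the quinone and reduction. It sets out from 8 and returns at 10: Teuber oxidation of 8 with ON(SO3K)2 in buffered aqueous acetone should give benzyl 4-methoxy-3,6-dioxo-2-pentylcyclohexa-1,4-diene-1-carboxylate F5, and reduction of F5 with Na2S2O4 in a two-phase system gives 10.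

**Step 7.** The hindered phenoxide may attack sulfur, transferring the sulfonyl group to the phenol and returning 4, or may add at C6 or C2 with ring opening, instead of substituting at C4. Reaction through the chelated oxygen is a lesser concern. The fallback removes the sulfur electrophile by using a halide as leaving group. It sets out from 4 and returns at 11: bromination of 4 with PBr3 in DMF should give methyl 4-bromo-2-oxo-6-pentyl-2H-pyran-5-carboxylate F6, and the potassium phenoxide of 10 (K2CO3, acetone) displaces bromide from F6 by addition–elimination to give 11.

**Step 1 (with step 2).** O-Acylation, acylation of both methylene groups, or retro-Claisen loss of the hexanoyl group during lactonisation would lower the supply of 4. The fallback builds the pyranone from a β-keto ester and a malonyl unit. It sets out from 2 and returns at 4, bypassing 3.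
- Acid chloride 2 would acylate Meldrum's acid (pyridine, CH2Cl2) to give 5-(1-hydroxyhexylidene)-2,2-dimethyl-1,3-dioxane-4,6-dione F7.
- Methanolysis of F7 in refluxing methanol gives methyl 3-oxooctanoate F8.
- Malonyl dichloride acylates F8 at carbon and closes the lactone through the ketone enol oxygen, a known route to 4-hydroxy-2-pyranone-5-carboxylates, giving 4.

## Further compounds

F1 | step 9 | methyl 2,4-dihydroxy-6-pentylbenzoate | CCCCCc1cc(O)cc(O)c1C(=O)OC
F2 | step 9 | methyl 4-(benzyloxy)-2-hydroxy-6-pentylbenzoate | CCCCCc1cc(OCc2ccccc2)cc(O)c1C(=O)OC
F3 | step 9 | methyl 4-(benzyloxy)-6-pentyl-2-(trifluoromethylsulfonyloxy)benzoate | CCCCCc1cc(OCc2ccccc2)cc(OS(=O)(=O)C(F)(F)F)c1C(=O)OC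
F4 | step 9 | methyl 4-(benzyloxy)-2-[3-(benzyloxycarbonyl)-4-hydroxy-6-methoxy-2-pentylphenoxy]-6-pentylbenzoate | CCCCCc1cc(OCc2ccccc2)cc(Oc2c(OC)cc(O)c(C(=O)OCc3ccccc3)c2CCCCC)c1C(=O)OC
F5 | step 6 | benzyl 4-methoxy-3,6-dioxo-2-pentylcyclohexa-1,4-diene-1-carboxylate | CCCCCC1=C(C(=O)OCc2ccccc2)C(=O)C=C(OC)C1=O
F6 | step 7 | methyl 4-bromo-2-oxo-6-pentyl-2H-pyran-5-carboxylate | CCCCCc1oc(=O)cc(Br)c1C(=O)OC
F7 | step 1 | 5-(1-hydroxyhexylidene)-2,2-dimethyl-1,3-dioxane-4,6-dione | CCCCCC(O)=C1C(=O)OC(C)(C)OC1=O
F8 | step 1 | methyl 3-oxooctanoate | CCCCCC(=O)CC(=O)OC
A1 | alternative 1 | 4-(tert-butoxycarbonyl)-3-hydroxy-5-pentylphenyl 4-(benzyloxy)-2-hydroxy-6-pentylbenzoate (para-depside) | CCCCCc1cc(OCc2ccccc2)cc(O)c1C(=O)Oc1cc(O)c(C(=O)OC(C)(C)C)c(CCCCC)c1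
A2 | alternative 1 | depsidone (dibenzo[b,e][1,4]dioxepin-11-one) carrying both pentyl chains, a benzyl ether on ring A and a tert-butyl ester on ring B | CCCCCc1cc(OCc2ccccc2)cc2c1C(=O)Oc1cc(O)c(C(=O)OC(C)(C)C)c(CCCCC)c1O2
A3 | alternative 2 | methyl 4-(benzyloxy)-2-{[(3Z)-2-oxonon-3-en-3-yl]oxy}-6-pentylbenzoate | CCCCC/C=C(\Oc1cc(OCc2ccccc2)cc(CCCCC)c1C(=O)OC)C(C)=O
A4 | alternative 2 | dibenzyl malonate | O=C(CC(=O)OCc1ccccc1)OCc1ccccc1
A5 | alternative 2 | benzyl 5-aryloxy-2,4-dioxo-6-pentylcyclohexane-1-carboxylate, aryl = ring A (racemic, all-trans isomer drawn) | CCCCC[C@@H]1[C@@H](C(=O)OCc2ccccc2)C(=O)CC(=O)[C@H]1Oc1cc(OCc2ccccc2)cc(CCCCC)c1C(=O)OC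
A6 | alternative 3 | 5-(benzyloxy)-3-(trifluoromethylsulfonyloxy)benzyne | C1#CC(OS(=O)(=O)C(F)(F)F)=CC(OCc2ccccc2)=C1
A7 | alternative 3 | benzyl 2-(benzyloxy)-5-hydroxy-4-methoxy-6-pentylbenzoate | CCCCCc1c(O)c(OC)cc(OCc2ccccc2)c1C(=O)OCc1ccccc1
A8 | alternative 3 | 2-[4-(benzyloxy)-3-(benzyloxycarbonyl)-6-methoxy-2-pentylphenoxy]-4-(benzyloxy)-6-(trifluoromethylsulfonyloxy)benzoic acid | OC(=O)c1c(OS(=O)(=O)C(F)(F)F)cc(OCc2ccccc2)cc1Oc1c(OC)cc(OCc2ccccc2)c(C(=O)OCc2ccccc2)c1CCCCC
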